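**Strategy.** Everything rests on opening ring A at the C3–C4 bond (drimane numbering). The key step exploits that ring A holds the gem-dimethyl carbon C4 and, 1,4 to it, the oxygenated C1: C4 is a latent tertiary radical and C1–C2–C3 a latent vinyl ketone. Iron-hydride hydrogen-atom transfer to an isopropenyl group therefore closes ring A by 6-endo radical conjugate addition, creating the quaternary C4 and the trans-decalin in one operation. The precursor is ring B alone: (R)-carvone bearing at C10 a methyl and an acryloyl group, the latter trans to isopropenyl. The carvone carbonyl (C9) later receives C11 and the carvone methyl (C12) is oxidised, giving the two formyl groups.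

Key step: step 4

Remark: drimane numbering is used for the decalin and for the matching atoms of the monocyclic precursors: C1 bears the ester oxygen, C4 the two methyls, C5 and C10 are the fusion carbons (C10 with the angular methyl), C7=C8 is the ring B alkene, C11 is the formyl carbon on C9 and C12 the one on C8.

**Route**

Step 1
Reactants: 1 (R)-(−)-carvone; 2 iodomethane
Product: 3 (5R,6S)-2,6-dimethyl-5-(prop-1-en-2-yl)cyclohex-2-en-1-one (trans-6-methylcarvone)
Conditions: LiN(iPr)2 (LDA), THF, −78 °C; MeI, −78 → 0 °C
Reagents that add atoms: iodomethane, CI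
Why: Kinetic α′-deprotonation of the enone and SN2 methylation of the lithium enolate (enolate alkylation) should give mainly the trans epimer; the minor C6 epimer is carried along because C6 is planarised again in step 2.

Step 2
Reactants: 3 trans-6-methylcarvone; 4 acrolein
Product: 5 (5S,6R)-6-(1-hydroxyprop-2-en-1-yl)-2,6-dimethyl-5-(prop-1-en-2-yl)cyclohex-2-en-1-one (both carbinol epimers)
Conditions: LiN(iPr)2, THF, −78 °C; acrolein, −78 °C; AcOH quench at −78 °C
Reagents that add atoms: acrolein, C=CC=O
Why: Lithium enolate aldol addition (1,2-addition to the enal) should take place on the face of the tetrasubstituted enolate anti to the neighbouring isopropenyl group, which puts the new carbon chain trans and the methyl cis to isopropenyl, i.e. the C5/C10 relationship of the target; the cold acidic quench guards against retro-aldol.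

Step 3
Reactants: 5 aldol adduct
Product: 6 (5S,6R)-2,6-dimethyl-6-(prop-2-enoyl)-5-(prop-1-en-2-yl)cyclohex-2-en-1-one
Conditions: Dess–Martin periodinane, CH2Cl2, 0 °C → rt
Reagents that add atoms: none
Why: Dess–Martin oxidation of the secondary allylic alcohol should give the vinyl ketone under neutral conditions, both carbinol epimers converging; the quaternary carbon between the two carbonyls cannot enolise, so its configuration is secure.

Step 4
Reactants: 6 acryloyl isopropenyl cyclohexenone
Product: 7 (4aS,8aR)-2,5,5,8a-tetramethyl-4,4a,5,6,7,8a-hexahydronaphthalene-1,8-dione (trans-fused 11-nordrim-7-ene-1,9-dione)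
Conditions: Fe(acac)3 (0.3 equiv), PhSiH3, EtOH/ethylene glycol (5:1), degassed, dilute, 60 °C
Reagents that add atoms: none
Why: An iron hydride formed from Fe(acac)3 and PhSiH3 in ethanol transfers a hydrogen atom to the terminal CH2 of the isopropenyl group, the tertiary C4 radical adds to the β-carbon C3 of the vinyl ketone, and the α-keto radical at C2 is reduced by divalent iron to the enolate and protonated by ethanol, which returns trivalent iron. The closest known reaction type is the iron-mediated reductive olefin–enone coupling (HAT-initiated Giese cyclisation), which is established for closing six-membered rings onto gem-dimethyl carbons of carvone-derived substrates. Ring A closes in the 6-endo-trig mode, since the nucleophilic tertiary radical attacks the electron-poor terminus C3 and the 5-exo attack at C2 is polarity-mismatched. No stereocentre is created (C4 carries two methyls, C2 and C3 are CH2); the trans ring fusion follows from the trans arrangement of the C5 and C10 side chains set in step 2, which can meet only in the diequatorial conformer. The step needs hydrogen-atom delivery to the electron-rich 1,1-disubstituted alkene and not to the two enone alkenes, which the preference of the iron hydride for alkenes that give tertiary radicals should secure. The ring B enone is out of reach of the C4 radical, because only a four-membered or a bridged 5-endo closure would be possible there.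

Step 5
Reactants: 7 bicyclic diketone
Product: 8 (4aS,8R,8aR)-8-hydroxy-2,5,5,8a-tetramethyl-4a,5,6,7,8,8a-hexahydro-4H-naphthalen-1-one (1β-hydroxy-11-nordrim-7-en-9-one)
Conditions: NaBH4 (0.4 equiv), MeOH/CH2Cl2 (1:1), −78 → −40 °C
Reagents that add atoms: none
Why: Chemoselective borohydride reduction should take the saturated C1 ketone before the conjugated and more hindered C9 enone carbonyl, and axial hydride delivery on the α-face, anti to the axial C10 methyl, should give the equatorial 1β-alcohol (C1 R).

Step 6
Reactants: 8 1β-hydroxy enone; 9 (trimethylsilyl)methyllithium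
Product: 11 drima-7,9(11)-dien-1β-ol, via β-hydroxysilane 10 (not isolated)
Conditions: Me3SiCH2Li (3.5 equiv), anhydrous CeCl3, THF, −78 → 0 °C; aq. NH4Cl; crude in MeCN, 48% aq. HF, rt
Reagents that add atoms: (trimethylsilyl)methyllithium, [Li]C[Si](C)(C)C
Why: Peterson olefination: the weakly basic organocerium reagent should add 1,2 to the hindered enone carbonyl without retro-aldol cleavage of the aldolate, and acid-induced elimination of the β-hydroxysilane can give only the exocyclic C9=C11 methylene because the silyl group directs the elimination; no stereocentre is set.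

Step 7
Reactants: 11 drima-7,9(11)-dien-1β-ol; 12 (E)-3-(4-methoxyphenyl)prop-2-enoyl chloride
Product: 13 drima-7,9(11)-dien-1β-yl (E)-4-methoxycinnamate
Conditions: Et3N, DMAP (cat.), CH2Cl2, 0 → 40 °C
Reagents that add atoms: (E)-4-methoxycinnamoyl chloride, COc1ccc(/C=C/C(Cl)=O)cc1
Why: DMAP-catalysed acylation of the only hydroxyl group, the equatorial 1β-alcohol, with the acid chloride should give the ester with retention at C1, since the C1–O bond is not touched.

Step 8
Reactants: 13 diene ester
Product: 15 11-hydroxydrim-7-en-1β-yl (E)-4-methoxycinnamate, via alkylborane 14 (not isolated)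
Conditions: 9-BBN (1.5 equiv), THF, 0 °C → rt; then NaBO3·4H2O, H2O, rt
Reagents that add atoms: 9-borabicyclo[3.3.1]nonane, [H]B1C2CCCC1CCC2 (boron stays only in 14); sodium perborate tetrahydrate NaBO3·4H2O, [Na+].[Na+].O[B-]1(O)OO[B-](O)(O)OO1 (source of the C11 oxygen)
Why: Hydroboration–oxidation: the bulky borane should add to the terminal carbon C11 of the 1,1-disubstituted alkene, leave the trisubstituted C7=C8 bond and the electron-poor cinnamate alkene alone, and deliver hydrogen to C9 on the α-face anti to the axial C10 methyl, so that C9 receives the α-hydrogen and the β-CH2OH group as in the target; perborate oxidation spares the ester.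

Step 9
Reactants: 15 1β-acyloxy drimenol
Product: 16 11,12-dihydroxydrim-7-en-1β-yl (E)-4-methoxycinnamate
Conditions: SeO2 (0.3 equiv), t-BuOOH (3 equiv), salicylic acid (cat.), CH2Cl2, rt, stopped before full conversion
Reagents that add atoms: tert-butyl hydroperoxide, CC(C)(C)OO (terminal oxidant); SeO2, O=[Se]=O (oxygen carrier)
Why: SeO2 allylic hydroxylation (ene reaction, then 2,3-sigmatropic shift) should occur at the more substituted alkene terminus C8, where the methyl C12 is preferred over the hindered methine C9 as in the oxidation of drimenyl esters, so the alkene stays at C7=C8 and C9 is not touched.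

Step 10
Reactants: 16 diol
Product: 17 1β-[(E)-4-methoxycinnamoyloxy]polygodial, (1R,5S,9R,10S)
Conditions: (COCl)2, DMSO, CH2Cl2, −78 °C; Et3N, −78 → −30 °C; cold pH 7 phosphate buffer
Reagents that add atoms: none
Why: Double Swern oxidation should convert both primary alcohols to the 1,4-dialdehyde, since activating both hydroxyls at once avoids lactol formation and the cold amine step with neutral quench should preserve the base-sensitive C9 centre and the C7=C8 position, as in the diol-to-dialdehyde conversion known for polygodial.

**Compound list**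

1 | (R)-(−)-carvone | CC(=C)[C@@H]1CC=C(C)C(=O)C1 | starting material
2 | iodomethane | CI | starting material
3 | (5R,6S)-2,6-dimethyl-5-(prop-1-en-2-yl)cyclohex-2-en-1-one (trans-6-methylcarvone, major epimer) | CC(=C)[C@@H]1CC=C(C)C(=O)[C@H]1C | intermediate
4 | acrolein | C=CC=O | starting material
5 | (5S,6R)-6-(1-hydroxyprop-2-en-1-yl)-2,6-dimethyl-5-(prop-1-en-2-yl)cyclohex-2-en-1-one (carbinol epimers) | CC(=C)[C@@H]1CC=C(C)C(=O)[C@@]1(C)C(O)C=C | intermediate
6 | (5S,6R)-2,6-dimethyl-6-(prop-2-enoyl)-5-(prop-1-en-2-yl)cyclohex-2-en-1-one | CC(=C)[C@@H]1CC=C(C)C(=O)[C@@]1(C)C(=O)C=C | intermediate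
7 | (4aS,8aR)-2,5,5,8a-tetramethyl-4,4a,5,6,7,8a-hexahydronaphthalene-1,8-dione (11-nordrim-7-ene-1,9-dione) | O=C1CCC(C)(C)[C@@H]2CC=C(C)C(=O)[C@@]12C | intermediate
8 | (4aS,8R,8aR)-8-hydroxy-2,5,5,8a-tetramethyl-4a,5,6,7,8,8a-hexahydro-4H-naphthalen-1-one (1β-hydroxy-11-nordrim-7-en-9-one) | O[C@@H]1CCC(C)(C)[C@@H]2CC=C(C)C(=O)[C@@]12C | intermediate
9 | (trimethylsilyl)methyllithium | [Li]C[Si](C)(C)C | starting material
10 | 9α-[(trimethylsilyl)methyl]-11-nordrim-7-ene-1β,9β-diol (expected epimer from α-face addition) | O[C@@H]1CCC(C)(C)[C@@H]2CC=C(C)[C@@](O)(C[Si](C)(C)C)[C@@]12C | intermediate (not isolated)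
11 | drima-7,9(11)-dien-1β-ol | O[C@@H]1CCC(C)(C)[C@@H]2CC=C(C)C(=C)[C@@]12C | intermediate
12 | (E)-3-(4-methoxyphenyl)prop-2-enoyl chloride | COc1ccc(/C=C/C(Cl)=O)cc1 | starting material
13 | drima-7,9(11)-dien-1β-yl (E)-4-methoxycinnamate | COc1ccc(/C=C/C(=O)O[C@@H]2CCC(C)(C)[C@@H]3CC=C(C)C(=C)[C@@]23C)cc1 | intermediate
14 | 11-(9-borabicyclo[3.3.1]nonan-9-yl)drim-7-en-1β-yl (E)-4-methoxycinnamate | COc1ccc(/C=C/C(=O)O[C@@H]2CCC(C)(C)[C@@H]3CC=C(C)[C@H](CB4C5CCCC4CCC5)[C@@]23C)cc1 | intermediate (not isolated)
15 | 11-hydroxydrim-7-en-1β-yl (E)-4-methoxycinnamate | COc1ccc(/C=C/C(=O)O[C@@H]2CCC(C)(C)[C@@H]3CC=C(C)[C@H](CO)[C@@]23C)cc1 | intermediate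
16 | 11,12-dihydroxydrim-7-en-1β-yl (E)-4-methoxycinnamate | COc1ccc(/C=C/C(=O)O[C@@H]2CCC(C)(C)[C@@H]3CC=C(CO)[C@H](CO)[C@@]23C)cc1 | intermediate
17 | 1β-[(E)-4-methoxycinnamoyloxy]polygodial, (1R,5S,9R,10S) | COc1ccc(/C=C/C(=O)O[C@@H]2CCC(C)(C)[C@@H]3CC=C(C=O)[C@H](C=O)[C@@]23C)cc1 | target

**Totals**

Total step count: 10. Longest linear sequence: 10 steps, from (R)-(−)-carvone 1.

**Steps most likely to fail**

Step 9. The risk is over-oxidation of C12 to the aldehyde level, capture of that aldehyde by the free C11 hydroxyl as a lactol and further oxidation to a lactone, together with sluggish conversion. The fallback sets out from 15 and masks C11 first. TBSCl and imidazole in DMF should give the 11-O-tert-butyldimethylsilyl ether F1. Stoichiometric SeO2 in dioxane at 80 °C, buffered with pyridine, then takes C12 deliberately to the aldehyde level, giving the 12-oxo silyl ether F2. Luche reduction (NaBH4, CeCl3·7H2O, MeOH, 0 °C) should give the 12-hydroxy silyl ether F3. HF·pyridine in THF removes the silyl group, and the sequence comes back to the route at 16.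

Step 6. The risk is retro-aldol fragmentation of the metal aldolate at the C1–C10 bond, or γ-deprotonation of the enone in place of addition to the hindered carbonyl. The fallback sets out from 8 and removes the free hydroxyl before the olefination. Acylation with 12 (Et3N, DMAP, CH2Cl2) should give 1β-[(E)-4-methoxycinnamoyloxy]-11-nordrim-7-en-9-one F4. Non-basic methylenation of the ketone with Zn, CH2Br2 and TiCl4 in THF/CH2Cl2 then tolerates the ester, and the sequence comes back to the route at 13.

Step 5. The risk is concurrent hydride attack on the enone carbonyl, which would erode the differentiation of C1 and C9. The fallback sets out from 7 and reduces both carbonyls on purpose with excess NaBH4 and CeCl3·7H2O in MeOH at 0 °C → rt, giving 11-nordrim-7-ene-1β,9-diol F5 (either C9 epimer serves). Activated MnO2 in CH2Cl2 then reoxidises only the allylic C9 alcohol, and the sequence comes back to the route at 8.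

**Further compounds**

F1 | step 9 | 11-(tert-butyldimethylsilyloxy)drim-7-en-1β-yl (E)-4-methoxycinnamate | COc1ccc(/C=C/C(=O)O[C@@H]2CCC(C)(C)[C@@H]3CC=C(C)[C@H](CO[Si](C)(C)C(C)(C)C)[C@@]23C)cc1
F2 | step 9 | 11-(tert-butyldimethylsilyloxy)-12-oxodrim-7-en-1β-yl (E)-4-methoxycinnamate | COc1ccc(/C=C/C(=O)O[C@@H]2CCC(C)(C)[C@@H]3CC=C(C=O)[C@H](CO[Si](C)(C)C(C)(C)C)[C@@]23C)cc1
F3 | step 9 | 11-(tert-butyldimethylsilyloxy)-12-hydroxydrim-7-en-1β-yl (E)-4-methoxycinnamate | COc1ccc(/C=C/C(=O)O[C@@H]2CCC(C)(C)[C@@H]3CC=C(CO)[C@H](CO[Si](C)(C)C(C)(C)C)[C@@]23C)cc1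
F4 | step 6 | 1β-[(E)-4-methoxycinnamoyloxy]-11-nordrim-7-en-9-one | COc1ccc(/C=C/C(=O)O[C@@H]2CCC(C)(C)[C@@H]3CC=C(C)C(=O)[C@@]23C)cc1
F5 | step 5 | 11-nordrim-7-ene-1β,9β-diol (expected major C9 epimer) | O[C@@H]1CCC(C)(C)[C@@H]2CC=C(C)[C@H](O)[C@@]12C
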